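## Structural features

The target 24 is built on a nine-membered lactam, N4–C9a(=O)–C9–C10–C11–C12–C1(=O)–C2–C3, that carries a ketone at C1. A four-carbon tether (C5–C8) joins N4 to C9 and closes an azepan-2-one on the N4–C9a–C9 edge. An α-methyl γ-lactone (C11–O–C14(=O)–C13(Me)–C12) is cis-fused across C11–C12, and a second, cis-2,4-disubstituted γ-lactone (C18–C21, methyl on C20) hangs from C3. Five of the eight stereocentres (C9, C10, C11, C12, C13) are contiguous along one flank of the medium ring; C3 and C18 form a vicinal amino-alcohol pair. Fragile points are the β-acyloxy ketone (C1/C12/C11–O), the epimerisable centres C12, C13 and C20, and both lactones; a free amine at C3 would also attack the side lactone (O→N acyl shift). The real difficulty is the nine-membered ring itself, which resists end-to-end closure and must be formed next to a dense stereochemical array. The feature exploited is that C10–C11–C12 is a three-carbon bridge between C9 and C1: without it the ring is the six-membered β-keto lactam N4–C9a–C9–C1–C2–C3, and C12 is 1,5-related to the C1 carbonyl, so a C12 radical can add to C1 and the C1–C9 bond can then break.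

## Logic of the disconnections

**N4–C5 (24 ⇒ 23 ⇒ 22).** The azepanone is opened at the lactam N–alkyl bond, the only ring bond that can be made without creating or disturbing a stereocentre. This leaves a monocyclic medium ring with a halobutyl chain on C9. The forward step must form the amidate and cyclise it without enolising the β-acyloxy ketone; hence the chloride 22 is first exchanged to the iodide 23 so that the closure can be run cold with one equivalent of base.

**C1–C12 cut, C1–C9 restored (22 ⇒ 21).** This is the three-carbon ring contraction in the retrosynthetic sense. The medium ring and two stereocentres (C9, C12) disappear, leaving a piperidine-2,4-dione with a quaternary C9 whose configuration does not matter. The forward step needs the C12 radical to add to the hindered ketone faster than it is reduced, attack at the ketone and not the lactam carbonyl, and hydrogen delivery to one face of the C9 radical. C12 is fixed by ring fusion.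

**C9–C8 (21 ⇒ 19 + 20).** The chlorobutyl chain is removed as a bifunctional electrophile. The gain is a monosubstituted, strongly acidic dione. The demand is C- over O-alkylation at a hindered carbon and discrimination of iodide from chloride.

**N4–C9a and C9–C1 (19 ⇒ 17 ⇒ 16 + 9).** The dione is opened to a β-keto thioester with a protected amine, and this is cut at C9–C1 into a thioester nucleophile and an acyl donor. A Knoevenagel/Michael construction of C9–C10 on a preformed dione was set aside because it would leave C10 and C11 to an open transition state with no reliable control element. The forward Claisen step must enolise only the thioester in the presence of two lactones, a carbamate and a selenide, which calls for soft enolisation.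

**C–S, C12–Se and oxidation level (16 ⇒ 15 ⇒ 14 ⇒ 13).** The thioester goes back to the acid, the selenide to the butenolide, and the acid to the aldehyde. Selenol is added before any base is used, because the γ-hydrogen of the butenolide (C11–H) is acidic and would put C11 at risk. The addition must place selenium anti to the C11 chain and set C13 by protonation anti to selenium.

**C10–C11 (13 ⇒ 11 + 12; 11 ⇒ 10).** The bond between the two carbinol-flank centres is cut to an (E)-enal and a silyloxyfuran. Both stereocentres then come from one catalyst-controlled step, and the target's unlike (syn) C10/C11 relationship is the one that iminium catalysis of this addition is expected to favour. The demand is high facial control at the β-carbon and syn simple diastereoselection.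

**Acyl activation, ester and C20 (9 ⇒ 8 ⇒ 7 ⇒ 6).** The acyl donor goes back to the acid and its tert-butyl ester; C20–H is removed to an exocyclic alkene. The ester must be cleaved without freeing the amine, and hydrogenation must occur anti to the C18 substituent.

**C18–C19 and lactone C–O (6 ⇒ 3 + 4; 3 ⇒ 2 ⇒ 1).** The side lactone is cut to an aspartate-derived α-amino aldehyde and a 2-(alkoxycarbonyl)allyl unit. C3 comes from the chiral pool, and C18 must be set syn to nitrogen by chelation control. A tert-butyl ester is used on the β-carboxyl so that the new hydroxyl can lactonise only onto the acrylate ester.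

## Other disconnections considered

**Alternative 1:** The fused lactone is cut at C11–C12 and at O–C14, giving aldehyde A1 (C9 and C10 already set) and the methylsuccinate thioester A2. In the forward step the E boron enolate of A2, formed at C12, would add to A1 in an anti aldol, and acid would close the lactone to A3.
- In its favour: the anti-aldol/lactonisation sequence maps directly onto the cis C10/C1 relationship on the lactone, C13 comes from the pool, and C9 is set in an acyclic precursor by ionic chemistry. On C9 it is better than the chosen plan, which leaves that centre to a hydrogen-atom transfer.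
- Against it: the aldehyde carries an epimerisable α-centre, the aldol is a double-stereodifferentiating reaction whose facial outcome relative to C10 is not assured, and after A3 the nine-membered ring is still unmade. It would have to be closed as a medium-ring lactam or by C1–C2 bond formation, both entropically poor.
- Comparison: on stereocontrol of C9, C11 and C12 this route is equal or better; on ring construction and on the number of steps after the key step the chosen plan is clearly shorter, since the medium ring and the ketone appear together.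

**Alternative 2:** The cut is at C2–C3 and O–C1, with N4–C9a to follow. The Z-nitrone A4 would add across the C12 vinyl group to give the isoxazolidine A5 inside a twelve-membered ring. N–O cleavage, transannular lactamisation onto the C9a ester and oxidation at C1 would then finish the skeleton.
- In its favour: a twelve-membered closure is easier than a nine-membered one, the cycloaddition is thermal and reagent-free, either C1 epimer is usable, and C9–C13 are all fixed beforehand. On C9 and on freedom from tin it is better than the chosen plan.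
- Against it: C3 has to be created in a macrocyclic cycloaddition whose facial selectivity rests on the neighbouring C18 and on ring conformation; in the chosen plan C3 is bought with aspartic acid. The acyclic precursor is long, high dilution is needed, and three operations follow the key step.
- Comparison: mechanistically equal in risk (regio- and facial selectivity there, radical rate competition here); worse in step economy.

**Alternative 3:** The cut is at N4–C3 with O–C1 restored. The bicyclic O-allyl lactim ether A6 would undergo an imidate-to-amide [3,3] shift, thermally or with PdCl2(MeCN)2, to the nine-membered lactam A7 with a Z C1=C2 alkene.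
- In its favour: the imidate-to-amide change gives a strong driving force, chirality is transferred suprafacially from C1 to C3, and the azepane and C9 are already in place. On stereospecificity it is better than a hydrogen-atom transfer.
- Against it: the C–N bond must form at a carbon bearing the bulky lactone, and a seven-membered cyclic imidate with a defined C1 centre and alkene geometry is hard to make. The product also lacks the C1 ketone, so the C1=C2 alkene would have to be oxidised regioselectively at C1.
- Comparison: equal or better on driving force and on C3/C9 definition; worse on precursor access and on post-rearrangement steps, because the chosen plan delivers the ketone in the ring-forming event.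

Key step: step 15

Assumption: 1, 4, 10, 12 and 20 are bought. The C9 configuration of 17, 19 and 21 is left open because that centre becomes trigonal in step 15; 21 is drawn as one epimer (3R) only for definiteness. The C13 descriptor changes from R (15–21) to S (22–24) because of the CIP rank of selenium, not by inversion.

Step 1
Reactants: 1 (2S)-4-tert-butoxy-2-[(tert-butoxycarbonyl)amino]-4-oxobutanoic acid
Product: 2 tert-butyl (3S)-3-[(tert-butoxycarbonyl)amino]-4-hydroxybutanoate
Conditions: i-BuOCOCl, N-methylmorpholine, THF, −15 °C; then NaBH4, H2O, 0 °C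
Reagents that add atoms: none
Why: Reduction of the mixed carbonic anhydride of the α-carboxyl group by NaBH4; the tert-butyl ester and the Boc group are inert and the stereocentre (later C3) is not touched.

Step 2
Reactants: 2 tert-butyl (3S)-3-[(tert-butoxycarbonyl)amino]-4-hydroxybutanoate
Product: 3 tert-butyl (3S)-3-[(tert-butoxycarbonyl)amino]-4-oxobutanoate
Conditions: TEMPO (10 mol%), PhI(OAc)2, CH2Cl2, rt
Reagents that add atoms: none
Why: Nitroxyl-catalysed oxidation stops at the aldehyde and is non-basic, which protects the α-amino stereocentre; 3 is used at once.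

Step 3
Reactants: 3 tert-butyl (3S)-3-[(tert-butoxycarbonyl)amino]-4-oxobutanoate; 4 ethyl 2-(bromomethyl)prop-2-enoate
Product: 6 tert-butyl (3S)-3-[(tert-butoxycarbonyl)amino]-3-[(2S)-4-methylidene-5-oxooxolan-2-yl]propanoate, via hydroxy diester 5 (not isolated)
Conditions: indium powder, THF/H2O (1:1), rt; then p-TsOH·H2O (5 mol%), CH2Cl2, rt
Reagents that add atoms: none
Why: Barbier-type 2-(ethoxycarbonyl)allylation: the allylindium species should add to the aldehyde held in a five-membered chelate with the NH-carbamate, from the face opposite the CH2CO2t-Bu arm, giving the syn (4S,5S) amino alcohol 5 and so (18S). Acid then closes the α-methylene γ-lactone on the ethyl ester, the tert-butyl ester being too hindered to compete.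

Step 4
Reactants: 6 tert-butyl (3S)-3-[(tert-butoxycarbonyl)amino]-3-[(2S)-4-methylidene-5-oxooxolan-2-yl]propanoate
Product: 7 tert-butyl (3S)-3-[(tert-butoxycarbonyl)amino]-3-[(2S,4S)-4-methyl-5-oxooxolan-2-yl]propanoate
Conditions: H2 (1 atm), 10% Pd/C, EtOAc, rt
Reagents that add atoms: none
Why: Heterogeneous hydrogenation of the exocyclic alkene (directly or after palladium-mediated migration into the ring); hydrogen should be delivered to the lactone face away from the C18 substituent, so the new methyl group ends cis to it (20S).

Step 5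
Reactants: 7 tert-butyl (3S)-3-[(tert-butoxycarbonyl)amino]-3-[(2S,4S)-4-methyl-5-oxooxolan-2-yl]propanoate
Product: 8 (3S)-3-[(tert-butoxycarbonyl)amino]-3-[(2S,4S)-4-methyl-5-oxooxolan-2-yl]propanoic acid
Conditions: CeCl3·7H2O, NaI, MeCN, 80 °C
Reagents that add atoms: none
Why: Lewis-acid cleavage of a tert-butyl ester by the CeCl3/NaI system, a known way to keep the N-Boc group of amino acid derivatives intact; the nitrogen is never set free, so it cannot attack the lactone.

Step 6
Reactants: 8 (3S)-3-[(tert-butoxycarbonyl)amino]-3-[(2S,4S)-4-methyl-5-oxooxolan-2-yl]propanoic acid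
Product: 9 tert-butyl N-[(1S)-3-(1H-benzotriazol-1-yl)-1-[(2S,4S)-4-methyl-5-oxooxolan-2-yl]-3-oxopropyl]carbamate
Conditions: 1H-benzotriazole, DCC, CH2Cl2, 0 °C → rt
Reagents that add atoms: 1H-benzotriazole, c1ccc2[nH]nnc2c1
Why: Carbodiimide-mediated acylation of benzotriazole gives a neutral, isolable acyl donor of the kind needed for the crossed Claisen step; no stereocentre is affected.

Step 7
Reactants: 10 3-methylfuran-2(5H)-one
Product: 11 trimethyl[(3-methylfuran-2-yl)oxy]silane
Conditions: Me3SiCl, Et3N, Et2O, 0 °C → rt
Reagents that add atoms: chlorotrimethylsilane, C[Si](C)(C)Cl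
Why: O-Silylation of the dienolate of the butenolide gives the aromatic 2-silyloxyfuran, the vinylogous nucleophile for step 8.

Step 8
Reactants: 11 trimethyl[(3-methylfuran-2-yl)oxy]silane; 12 (2E)-pent-2-enal
Product: 13 (3R)-3-[(2S)-4-methyl-5-oxo-2,5-dihydrofuran-2-yl]pentanal
Conditions: (2S,5S)-5-benzyl-2-tert-butyl-3-methylimidazolidin-4-one·2,4-dinitrobenzoic acid (20 mol%), H2O (2 equiv), CH2Cl2, −70 °C
Reagents that add atoms: none
Why: Iminium-catalysed vinylogous Mukaiyama–Michael addition: the imidazolidinone forms the (E)-iminium ion of 12, its benzyl group blocks one face, and C5 of the furan should attack the exposed Re face of the β-carbon (C10, R). The open approach favoured by this catalyst class places ethyl and ring oxygen syn, which corresponds to (S) at C11; water removes the silyl group and turns the catalyst over.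

Step 9
Reactants: 13 (3R)-3-[(2S)-4-methyl-5-oxo-2,5-dihydrofuran-2-yl]pentanal
Product: 14 (3R)-3-[(2S)-4-methyl-5-oxo-2,5-dihydrofuran-2-yl]pentanoic acid
Conditions: NaClO2, NaH2PO4, 2-methylbut-2-ene, t-BuOH/H2O, 0 °C → rt
Reagents that add atoms: sodium chlorite, [Na+].[O-]Cl=O
Why: Pinnick oxidation converts the aldehyde into the acid under buffered, weakly acidic conditions that leave the butenolide and both stereocentres alone; the alkene scavenges hypochlorite.

Step 10
Reactants: 14 (3R)-3-[(2S)-4-methyl-5-oxo-2,5-dihydrofuran-2-yl]pentanoic acid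
Product: 15 (3R)-3-[(2S,3R,4R)-4-methyl-5-oxo-3-(phenylselanyl)oxolan-2-yl]pentanoic acid
Conditions: PhSeH (1.5 equiv), Et3N (20 mol%), THF, −20 → 0 °C
Reagents that add atoms: benzeneselenol, [SeH]c1ccccc1
Why: Conjugate addition of benzeneselenol to the butenolide: selenium should enter C12 anti to the C11 side chain, and the enolate should be protonated at C13 anti to the new C–Se bond, so methyl ends cis to selenium (the arrangement that is 13S in 24). The step also removes the acidic γ-hydrogen of the butenolide before any base is used and installs the radical precursor.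

Step 11
Reactants: 15 (3R)-3-[(2S,3R,4R)-4-methyl-5-oxo-3-(phenylselanyl)oxolan-2-yl]pentanoic acid
Product: 16 S-phenyl (3R)-3-[(2S,3R,4R)-4-methyl-5-oxo-3-(phenylselanyl)oxolan-2-yl]pentanethioate
Conditions: PhSH, DCC, DMAP (10 mol%), CH2Cl2, 0 °C
Reagents that add atoms: benzenethiol, Sc1ccccc1
Why: Steglich-type thioesterification; the S-phenyl thioester supplies the acidity needed for soft enolisation, and it is made after the selenol addition so that no thiolate meets a butenolide.

Step 12
Reactants: 16 S-phenyl (3R)-3-[(2S,3R,4R)-4-methyl-5-oxo-3-(phenylselanyl)oxolan-2-yl]pentanethioate; 9 tert-butyl N-[(1S)-3-(1H-benzotriazol-1-yl)-1-[(2S,4S)-4-methyl-5-oxooxolan-2-yl]-3-oxopropyl]carbamate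
Product: 17 S-phenyl (5S)-5-[(tert-butoxycarbonyl)amino]-5-[(2S,4S)-4-methyl-5-oxooxolan-2-yl]-2-{(1R)-1-[(2S,3R,4R)-4-methyl-5-oxo-3-(phenylselanyl)oxolan-2-yl]propyl}-3-oxopentanethioate (C2 epimers, enolisable)
Conditions: MgBr2·OEt2 (2.5 equiv), i-Pr2NEt (3 equiv), CH2Cl2, rt
Reagents that add atoms: none
Why: Crossed Claisen condensation under soft enolisation: MgBr2 and the amine should enolise only the S-phenyl thioester (lactones, carbamate and selenide stay untouched), and the magnesium enolate is C-acylated by the acylbenzotriazole to form C9–C1. The product is held as its chelated enolate, which stops further acylation; C9 forms as a mixture, which is harmless.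

Step 13
Reactants: 17 S-phenyl (5S)-5-[(tert-butoxycarbonyl)amino]-5-[(2S,4S)-4-methyl-5-oxooxolan-2-yl]-2-{(1R)-1-[(2S,3R,4R)-4-methyl-5-oxo-3-(phenylselanyl)oxolan-2-yl]propyl}-3-oxopentanethioate
Product: 19 (6S)-6-[(2S,4S)-4-methyl-5-oxooxolan-2-yl]-3-{(1R)-1-[(2S,3R,4R)-4-methyl-5-oxo-3-(phenylselanyl)oxolan-2-yl]propyl}piperidine-2,4-dione (C3 epimers, enolisable), via ammonium trifluoroacetate 18 (not isolated)
Conditions: CF3CO2H, CH2Cl2, 0 °C; then Et3N, CH2Cl2, 0 °C → rt
Reagents that add atoms: none
Why: Acidolysis of the Boc group, then neutralisation, lets the C3 amine attack the activated β-keto thioester (6-exo-trig lactamisation); this should be far faster than attack on the neighbouring γ-lactone. C3, C18 and C20 are untouched.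

Step 14
Reactants: 19 (6S)-6-[(2S,4S)-4-methyl-5-oxooxolan-2-yl]-3-{(1R)-1-[(2S,3R,4R)-4-methyl-5-oxo-3-(phenylselanyl)oxolan-2-yl]propyl}piperidine-2,4-dione; 20 1-chloro-4-iodobutane
Product: 21 (3R,6S)-3-(4-chlorobutyl)-6-[(2S,4S)-4-methyl-5-oxooxolan-2-yl]-3-{(1R)-1-[(2S,3R,4R)-4-methyl-5-oxo-3-(phenylselanyl)oxolan-2-yl]propyl}piperidine-2,4-dione
Conditions: Cs2CO3, DMF, 0 °C → rt
Reagents that add atoms: none
Why: C-Alkylation of the caesium enolate of the β-keto lactam (carbonate does not deprotonate the lactam N–H or the lactone α-hydrogens) with the iodide end of 20, iodide being displaced far faster than chloride. A quaternary C9 is formed, and either configuration serves.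

Step 15
Reactants: 21 (3R,6S)-3-(4-chlorobutyl)-6-[(2S,4S)-4-methyl-5-oxooxolan-2-yl]-3-{(1R)-1-[(2S,3R,4R)-4-methyl-5-oxo-3-(phenylselanyl)oxolan-2-yl]propyl}piperidine-2,4-dione
Product: 22 (3S,9S,10R,11S,12S,13S,18S,20S) nine-membered keto lactam: ring N4(H)–C9a(=O)–C9–C10–C11–C12–C1(=O)–C2–C3, 4-chlorobutyl on C9, ethyl on C10, α-methyl γ-lactone (C11–O–C14(=O)–C13(Me)–C12) cis-fused at C11/C12, (2S,4S)-4-methyl-5-oxooxolan-2-yl on C3
Conditions: Bu3SnH (1.3 equiv, syringe pump, 8 h), AIBN (20 mol%), PhH, 80 °C, 5 mM
Reagents that add atoms: none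
Why: Bu3Sn• abstracts the phenylselanyl group (C–Se far faster than C–Cl) to give the secondary C12 radical, which adds 5-exo-trig to the C1 ketone carbon; the alkoxy radical, held in a bicyclo[4.3.0] frame, then breaks the shared C1–C9 bond, restoring the C1 carbonyl and releasing the tertiary, amide-stabilised C9 radical, which takes hydrogen from Bu3SnH. The closest known reaction type is the Dowd–Beckwith three-carbon ring expansion of α-(3-halopropyl) β-keto esters. The transient cyclopentane is closed in the 5-exo mode; the nine-membered ring is not closed end to end but appears when the fusion bond of the bicycle is cut. C12: the new cyclopentane shares C11–C12 with the γ-lactone, so only a cis fusion is attainable and C1 ends cis to C10 whatever the configuration of the selenide. C9: the planar radical should be quenched on the face away from the ethyl group on C10, which gives H9 trans to ethyl as in 24; this is the least secure element. Selectivity needed: the ketone and not the lactam carbonyl (both 1,5-related to C12) should be attacked because an amide carbonyl is a far poorer radical acceptor and only scission of C1–C9 gives a stabilised radical. Cyclisation should win over premature reduction at low stannane concentration, and the chloride is inert.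

Step 16
Reactants: 22 nine-membered keto lactam with 4-chlorobutyl on C9
Product: 23 (3S,9S,10R,11S,12S,13S,18S,20S) nine-membered keto lactam as 22 but with 4-iodobutyl on C9
Conditions: NaI, acetone, 55 °C
Reagents that add atoms: sodium iodide, [Na+].[I-]
Why: Finkelstein exchange under neutral conditions (NaCl precipitates) turns the sluggish chloride into an iodide, so that the ring closure can be run cold.

Step 17
Reactants: 23 nine-membered keto lactam with 4-iodobutyl on C9
Product: 24 target: (3S,9S,10R,11S,12S,13S,18S,20S) tricyclic keto lactam in which C5–C8 link N4 to C9 (azepan-2-one fused to the nine-membered ring)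
Conditions: KN(SiMe3)2 (1.0 equiv), THF, −78 → 0 °C
Reagents that add atoms: none
Why: Intramolecular N-alkylation of the lactam (7-exo-tet): one equivalent of hindered amide base removes the N–H proton, the kinetically most accessible acid, at −78 °C, and the potassium amidate displaces the primary iodide on warming. No stereocentre is formed, and the short, cold contact with base is meant to spare C12, C13 and C20.

## Compound list

1 | (2S)-4-tert-butoxy-2-[(tert-butoxycarbonyl)amino]-4-oxobutanoic acid (Boc-L-Asp(Ot-Bu)-OH) | CC(C)(C)OC(=O)N[C@@H](CC(=O)OC(C)(C)C)C(=O)O | starting material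
2 | tert-butyl (3S)-3-[(tert-butoxycarbonyl)amino]-4-hydroxybutanoate | CC(C)(C)OC(=O)N[C@@H](CC(=O)OC(C)(C)C)CO | intermediate
3 | tert-butyl (3S)-3-[(tert-butoxycarbonyl)amino]-4-oxobutanoate | CC(C)(C)OC(=O)N[C@@H](CC(=O)OC(C)(C)C)C=O | intermediate
4 | ethyl 2-(bromomethyl)prop-2-enoate | C=C(CBr)C(=O)OCC | starting material
5 | 7-tert-butyl 1-ethyl (4S,5S)-5-[(tert-butoxycarbonyl)amino]-4-hydroxy-2-methylideneheptanedioate (not isolated) | CC(C)(C)OC(=O)C[C@@H]([C@@H](O)CC(=C)C(=O)OCC)NC(=O)OC(C)(C)C | intermediate
6 | tert-butyl (3S)-3-[(tert-butoxycarbonyl)amino]-3-[(2S)-4-methylidene-5-oxooxolan-2-yl]propanoate | CC(C)(C)OC(=O)C[C@@H]([C@@H]1CC(=C)C(=O)O1)NC(=O)OC(C)(C)C | intermediate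
7 | tert-butyl (3S)-3-[(tert-butoxycarbonyl)amino]-3-[(2S,4S)-4-methyl-5-oxooxolan-2-yl]propanoate | CC(C)(C)OC(=O)C[C@@H]([C@@H]1C[C@H](C)C(=O)O1)NC(=O)OC(C)(C)C | intermediate
8 | (3S)-3-[(tert-butoxycarbonyl)amino]-3-[(2S,4S)-4-methyl-5-oxooxolan-2-yl]propanoic acid | CC(C)(C)OC(=O)N[C@@H](CC(=O)O)[C@@H]1C[C@H](C)C(=O)O1 | intermediate
9 | tert-butyl N-[(1S)-3-(1H-benzotriazol-1-yl)-1-[(2S,4S)-4-methyl-5-oxooxolan-2-yl]-3-oxopropyl]carbamate | CC(C)(C)OC(=O)N[C@@H](CC(=O)n1nnc2ccccc12)[C@@H]1C[C@H](C)C(=O)O1 | intermediate
10 | 3-methylfuran-2(5H)-one | CC1=CCOC1=O | starting material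
11 | trimethyl[(3-methylfuran-2-yl)oxy]silane | Cc1ccoc1O[Si](C)(C)C | intermediate
12 | (2E)-pent-2-enal | CC/C=C/C=O | starting material
13 | (3R)-3-[(2S)-4-methyl-5-oxo-2,5-dihydrofuran-2-yl]pentanal | CC[C@@H]([C@@H]1OC(=O)C(C)=C1)CC=O | intermediate
14 | (3R)-3-[(2S)-4-methyl-5-oxo-2,5-dihydrofuran-2-yl]pentanoic acid | CC[C@@H]([C@@H]1OC(=O)C(C)=C1)CC(=O)O | intermediate
15 | (3R)-3-[(2S,3R,4R)-4-methyl-5-oxo-3-(phenylselanyl)oxolan-2-yl]pentanoic acid | CC[C@@H]([C@@H]1OC(=O)[C@@H](C)[C@H]1[Se]c1ccccc1)CC(=O)O | intermediate
16 | S-phenyl (3R)-3-[(2S,3R,4R)-4-methyl-5-oxo-3-(phenylselanyl)oxolan-2-yl]pentanethioate | CC[C@@H]([C@@H]1OC(=O)[C@@H](C)[C@H]1[Se]c1ccccc1)CC(=O)Sc1ccccc1 | intermediate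
17 | S-phenyl (5S)-5-[(tert-butoxycarbonyl)amino]-5-[(2S,4S)-4-methyl-5-oxooxolan-2-yl]-2-{(1R)-1-[(2S,3R,4R)-4-methyl-5-oxo-3-(phenylselanyl)oxolan-2-yl]propyl}-3-oxopentanethioate (C2 epimers) | CC[C@@H]([C@@H]1OC(=O)[C@@H](C)[C@H]1[Se]c1ccccc1)C(C(=O)Sc1ccccc1)C(=O)C[C@@H]([C@@H]1C[C@H](C)C(=O)O1)NC(=O)OC(C)(C)C | intermediate
18 | 5-ammonium trifluoroacetate corresponding to 17 (Boc removed; not isolated) | CC[C@@H]([C@@H]1OC(=O)[C@@H](C)[C@H]1[Se]c1ccccc1)C(C(=O)Sc1ccccc1)C(=O)C[C@@H]([C@@H]1C[C@H](C)C(=O)O1)[NH3+].[O-]C(=O)C(F)(F)F | intermediate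
19 | (6S)-6-[(2S,4S)-4-methyl-5-oxooxolan-2-yl]-3-{(1R)-1-[(2S,3R,4R)-4-methyl-5-oxo-3-(phenylselanyl)oxolan-2-yl]propyl}piperidine-2,4-dione (C3 epimers) | CC[C@@H]([C@@H]1OC(=O)[C@@H](C)[C@H]1[Se]c1ccccc1)C1C(=O)C[C@@H]([C@@H]2C[C@H](C)C(=O)O2)NC1=O | intermediate
20 | 1-chloro-4-iodobutane | ClCCCCI | starting material
21 | (3R,6S)-3-(4-chlorobutyl)-6-[(2S,4S)-4-methyl-5-oxooxolan-2-yl]-3-{(1R)-1-[(2S,3R,4R)-4-methyl-5-oxo-3-(phenylselanyl)oxolan-2-yl]propyl}piperidine-2,4-dione | CC[C@@H]([C@@H]1OC(=O)[C@@H](C)[C@H]1[Se]c1ccccc1)[C@]1(CCCCCl)C(=O)C[C@@H]([C@@H]2C[C@H](C)C(=O)O2)NC1=O | intermediate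
22 | (3S,9S,10R,11S,12S,13S,18S,20S) nine-membered keto lactam (N4–H), 4-chlorobutyl on C9, ethyl on C10, cis-fused α-methyl γ-lactone at C11/C12, (2S,4S)-4-methyl-5-oxooxolan-2-yl on C3 | CC[C@H]1[C@@H]2OC(=O)[C@@H](C)[C@@H]2C(=O)C[C@@H]([C@@H]2C[C@H](C)C(=O)O2)NC(=O)[C@H]1CCCCCl | intermediate
23 | as 22 with 4-iodobutyl on C9 | CC[C@H]1[C@@H]2OC(=O)[C@@H](C)[C@@H]2C(=O)C[C@@H]([C@@H]2C[C@H](C)C(=O)O2)NC(=O)[C@H]1CCCCI | intermediate
24 | CNP0311700.3: (3S,9S,10R,11S,12S,13S,18S,20S) tricyclic keto lactam, azepan-2-one (N4, C5–C8, C9, C9a) fused to the nine-membered ring | CC[C@H]1[C@@H]2OC(=O)[C@@H](C)[C@@H]2C(=O)C[C@@H]([C@@H]2C[C@H](C)C(=O)O2)N2CCCC[C@@H]1C2=O | target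

## Step count and least certain steps

Total: 17 steps. Longest linear sequence: 12 steps (1 → 24 through steps 1–6 and 12–17); the branch from 10 (steps 7–11) joins at step 12.

**Step 15 (key step).** Most likely failure: premature hydrogen transfer to the C12 radical before the slow addition to the hindered ketone, and poor facial selectivity in the hydrogen transfer to C9. Fallback, setting out from 21 and returning at 22: the polarity is reversed so that the radical sits on C1 and C9 is set by protonation. Oxidation of the selenide with excess buffered m-CPBA would give the selenone F1, whose mild-base β-elimination (NaHCO3) would give the butenolide F2. SmI2 in THF/t-BuOH would form the C1 ketyl, which should add 5-exo to the butenolide β-carbon and give the tricyclic tertiary alcohol F3; C13 could be equilibrated with DBU at this ketone-free stage if the enolate protonation goes the wrong way. Hypoiodite alkoxy-radical fragmentation (PhI(OAc)2, I2, visible light) should cleave C1–C9 to the nine-membered α-iodo lactam F4, and zinc dust in AcOH would reduce the C–I bond through the zinc enolate to 22.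

**Step 12.** Most likely failure: slow C-acylation of the β-branched enolate, with self-condensation of the acyl donor taking over. Fallback, setting out from 8 and returning at 17: the electrophile is changed from an acyl donor to an aldehyde. Mixed-anhydride/NaBH4 reduction of 8 would give the alcohol F5, and TEMPO/PhI(OAc)2 the β-amino aldehyde F6. A direct soft-enolisation aldol addition of 16 to F6 (MgBr2·OEt2, i-Pr2NEt) would give the β-hydroxy thioester F7, and Parikh–Doering oxidation would give 17.

**Step 14.** Most likely failure: O-alkylation at the C1 enolate oxygen, because quaternisation next to the branched C10 is slow with an unactivated iodide. Fallback, setting out from 19 and returning at 21: an activated allylic electrophile is used and the alkene is then saturated. Alkylation with excess (E)-1,4-dichlorobut-2-ene (K2CO3, acetone) would give the chlorobutenyl dione F8, and diimide (2-nitrobenzenesulfonohydrazide, Et3N) would reduce the isolated alkene to 21 without touching selenide or chloride.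

**Step 3.** Most likely failure: weak chelation control (competing coordination by the ester) and hence erosion of the C18 configuration. Fallback, setting out from 3 and returning at 6: the unwanted adduct is converged by an invertive ring closure. The C18-epimeric hydroxy diester F9 would be separated, its ethyl ester saponified (LiOH, THF/H2O, 0 °C) to the hydroxy acid F10, and Mitsunobu lactonisation (PPh3, DIAD) would close the lactone with inversion at C18 to give 6.

**Step 17.** Most likely failure: proton transfer from C12–H or C2–H to the amidate, leading to epimerisation at C12 or β-elimination that opens the fused lactone. Fallback, setting out from 23 and returning at 24: the nitrogen–carbon bond is made under acid. Oxidation of the iodide with anhydrous Me3NO in DMSO would give the aldehyde F11; CF3CO2H/Et3SiH in CH2Cl2 would then close the cyclic hemiaminal F12 and reduce its N-acyliminium ion to 24.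

## Further compounds

F1 | step 15 | (3R,6S)-3-{(1R)-1-[(2S,3R,4R)-3-(benzeneselenonyl)-4-methyl-5-oxooxolan-2-yl]propyl}-3-(4-chlorobutyl)-6-[(2S,4S)-4-methyl-5-oxooxolan-2-yl]piperidine-2,4-dione | CC[C@@H]([C@@H]1OC(=O)[C@@H](C)[C@H]1[Se](=O)(=O)c1ccccc1)[C@]1(CCCCCl)C(=O)C[C@@H]([C@@H]2C[C@H](C)C(=O)O2)NC1=O
F2 | step 15 | (3R,6S)-3-(4-chlorobutyl)-3-{(1R)-1-[(2R)-4-methyl-5-oxo-2,5-dihydrofuran-2-yl]propyl}-6-[(2S,4S)-4-methyl-5-oxooxolan-2-yl]piperidine-2,4-dione (same C11 geometry as 21; descriptor changes with CIP ranking) | CC[C@@H]([C@@H]1OC(=O)C(C)=C1)[C@]1(CCCCCl)C(=O)C[C@@H]([C@@H]2C[C@H](C)C(=O)O2)NC1=O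
F3 | step 15 | tricyclic tertiary alcohol: C1(OH) bonded to C12, C1–C9 intact, lactone cis-fused at C11/C12 (C1 and C9 configurations not defined) | CC[C@H]1[C@@H]2OC(=O)[C@@H](C)[C@@H]2C2(O)C[C@@H]([C@@H]3C[C@H](C)C(=O)O3)NC(=O)C12CCCCCl
F4 | step 15 | 9-iodo analogue of 22 (C9 configuration not defined) | CC[C@H]1[C@@H]2OC(=O)[C@@H](C)[C@@H]2C(=O)C[C@@H]([C@@H]2C[C@H](C)C(=O)O2)NC(=O)C1(I)CCCCCl
F5 | step 12 | tert-butyl N-[(1S)-3-hydroxy-1-[(2S,4S)-4-methyl-5-oxooxolan-2-yl]propyl]carbamate | CC(C)(C)OC(=O)N[C@@H](CCO)[C@@H]1C[C@H](C)C(=O)O1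
F6 | step 12 | tert-butyl N-[(1S)-1-[(2S,4S)-4-methyl-5-oxooxolan-2-yl]-3-oxopropyl]carbamate | CC(C)(C)OC(=O)N[C@@H](CC=O)[C@@H]1C[C@H](C)C(=O)O1
F7 | step 12 | 3-hydroxy analogue of 17 (β-hydroxy thioester, C2 and C3 epimers) | CC[C@@H]([C@@H]1OC(=O)[C@@H](C)[C@H]1[Se]c1ccccc1)C(C(=O)Sc1ccccc1)C(O)C[C@@H]([C@@H]1C[C@H](C)C(=O)O1)NC(=O)OC(C)(C)C
F8 | step 14 | (3R,6S)-3-[(2E)-4-chlorobut-2-en-1-yl] analogue of 21 | CC[C@@H]([C@@H]1OC(=O)[C@@H](C)[C@H]1[Se]c1ccccc1)[C@]1(C/C=C/CCl)C(=O)C[C@@H]([C@@H]2C[C@H](C)C(=O)O2)NC1=O
F9 | step 3 | 7-tert-butyl 1-ethyl (4R,5S)-5-[(tert-butoxycarbonyl)amino]-4-hydroxy-2-methylideneheptanedioate | CC(C)(C)OC(=O)C[C@@H]([C@H](O)CC(=C)C(=O)OCC)NC(=O)OC(C)(C)C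
F10 | step 3 | (4R,5S)-7-tert-butoxy-5-[(tert-butoxycarbonyl)amino]-4-hydroxy-2-methylidene-7-oxoheptanoic acid | CC(C)(C)OC(=O)C[C@@H]([C@H](O)CC(=C)C(=O)O)NC(=O)OC(C)(C)C
F11 | step 17 | as 22 with 4-oxobutyl on C9 | CC[C@H]1[C@@H]2OC(=O)[C@@H](C)[C@@H]2C(=O)C[C@@H]([C@@H]2C[C@H](C)C(=O)O2)NC(=O)[C@H]1CCCC=O
F12 | step 17 | 5-hydroxy analogue of 24 (cyclic N-acyl hemiaminal, C5 epimers) | CC[C@H]1[C@@H]2OC(=O)[C@@H](C)[C@@H]2C(=O)C[C@@H]([C@@H]2C[C@H](C)C(=O)O2)N2C(O)CCC[C@@H]1C2=O
A1 | alternative 1 | methyl (2S,3R)-2-{4-[(tert-butyldiphenylsilyl)oxy]butyl}-3-formylpentanoate | CC[C@@H](C=O)[C@H](CCCCO[Si](c1ccccc1)(c1ccccc1)C(C)(C)C)C(=O)OC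
A2 | alternative 1 | methyl (2S)-4-(tert-butylsulfanyl)-2-methyl-4-oxobutanoate | CC(C)(C)SC(=O)C[C@H](C)C(=O)OC
A3 | alternative 1 | methyl (2S,3R)-3-[(2S,3S,4S)-3-[(tert-butylsulfanyl)carbonyl]-4-methyl-5-oxooxolan-2-yl]-2-{4-[(tert-butyldiphenylsilyl)oxy]butyl}pentanoate | CC[C@@H]([C@@H]1OC(=O)[C@@H](C)[C@@H]1C(=O)SC(C)(C)C)[C@H](CCCCO[Si](c1ccccc1)(c1ccccc1)C(C)(C)C)C(=O)OC
A4 | alternative 2 | Z-nitrone: N-oxide of the imine between the C3 aldehyde of the side lactone and the C5 amine of methyl (2S,3R)-2-(4-aminobutyl)-3-[(2S,3S,4S)-3-ethenyl-4-methyl-5-oxooxolan-2-yl]pentanoate | CC[C@@H]([C@@H]1OC(=O)[C@@H](C)[C@@H]1C=C)[C@H](CCCC/[N+]([O-])=C/[C@@H]1C[C@H](C)C(=O)O1)C(=O)OC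
A5 | alternative 2 | isoxazolidine (O–C1, C2–C3) bridged by the twelve-membered ring, methyl ester on C9 | CC[C@H]1[C@@H]2OC(=O)[C@@H](C)[C@@H]2[C@@H]2C[C@@H]([C@@H]3C[C@H](C)C(=O)O3)N(O2)CCCC[C@@H]1C(=O)OC
A6 | alternative 3 | bicyclic lactim ether: seven-membered cyclic imidate C9a(=N4)–O–C1–C12–C11–C10–C9 fused to the tetrahydroazepine, (E)-alkenyl side lactone on C1 (C1 configuration to be chosen) | CC[C@H]1[C@@H]2OC(=O)[C@@H](C)[C@@H]2C(/C=C/[C@@H]2C[C@H](C)C(=O)O2)OC2=NCCCC[C@@H]12
A7 | alternative 3 | bicyclic lactam with a Z C1=C2 alkene in the nine-membered ring | CC[C@H]1[C@@H]2OC(=O)[C@@H](C)[C@@H]2/C=C\[C@@H]([C@@H]2C[C@H](C)C(=O)O2)N2CCCC[C@@H]1C2=O
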